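**Retrosynthetic overview**

1. The route rests on one feature of the flavanone: C2 is the benzylic carbon of a 4′-alkoxy-3′-methoxybenzyl ether of O1 (the oxygen on C8a of ring A), so its C–H is a hydride donor towards DDQ, and C3 is the α-carbon of the ring A aryl ketone C4, which can be held as an enol acetate.
2. Key disconnection C2–C3: ring C is closed last by oxidative C–H cyclisation of the enol acetate onto the O-aryl oxocarbenium ion, with a chiral phosphate counter-anion meant to set C2 as S.
3. The precursor comes from a ring A acetophenone by O-benzylation of its unhindered ortho hydroxyl with MOM-protected vanillyl chloride (ring B), MOM protection of the hindered ortho hydroxyl (an ether, not an ester) and enolate O-acetylation.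
4. The 1,1-dimethylallyl group is placed by Claisen rearrangement of the 4-O-prenyl ether of 2,4,6-trihydroxyacetophenone: the para position carries the acetyl group and the two ortho positions are equivalent, so only one product can form.
5. Rings A and B are bought (trihydroxyacetophenone, vanillin); ring C is the only ring formed; acidic removal of three MOM ethers ends the route.

Key step: step 10

Remark: flavanone numbering (O1, C2, C3, C4, C4a, C5 to C8, C8a, primed locants for ring B) is used in the discussion; the target is the 2S enantiomer.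
Assumption: the sense of induction of the chiral phosphate in step 10 cannot be predicted; the enantiomer that delivers the 2S flavanone is fixed in a first screen and the route is written for it.

**Route**

Step 1
Reactants: 1 2,4,6-trihydroxyacetophenone; 2 prenyl bromide (1-bromo-3-methylbut-2-ene)
Product: 3 1-[2,6-dihydroxy-4-(3-methylbut-2-enyloxy)phenyl]ethanone
Conditions: 2 (1.0 equiv), K2CO3 (1.0 equiv), acetone, rt
Reagents that add atoms: none
Why: Williamson ether synthesis in which the 4-OH, the most acidic hydroxyl and the only one outside the O–H···O=C chelate, is alkylated first, while one equivalent of bromide and a mild carbonate base in acetone keep bis-ether formation and C-prenylation low.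

Step 2
Reactants: 3 1-[2,6-dihydroxy-4-(3-methylbut-2-enyloxy)phenyl]ethanone
Product: 5 1-[2,4,6-trihydroxy-3-(2-methylbut-3-en-2-yl)phenyl]ethanone, via cyclohexadienone 4 (not isolated)
Conditions: PhNEt2, 185 °C, Ar
Reagents that add atoms: none
Why: Aromatic Claisen rearrangement, a [3,3] shift with allyl inversion that delivers the 1,1-dimethylallyl group to an ortho carbon; the para carbon bears the acetyl group so no Cope relay to a normal prenyl group is possible, and the two ortho carbons are equivalent, so tautomerisation of dienone 4 should give a single regioisomer.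

Step 3
Reactants: 5 1-[2,4,6-trihydroxy-3-(2-methylbut-3-en-2-yl)phenyl]ethanone
Product: 6 1-[2,6-dihydroxy-4-(methoxymethoxy)-3-(2-methylbut-3-en-2-yl)phenyl]ethanone
Conditions: MOMCl (1.05 equiv), iPr2NEt (1.2 equiv), CH2Cl2, 0 °C
Reagents that add atoms: chloromethyl methyl ether (MOMCl), COCCl
Why: Selective O-alkylation (acetal formation) of the 4-OH, which is para to the acetyl group, the most acidic hydroxyl and not hydrogen-bonded to the carbonyl, with a small and very reactive electrophile that is little slowed by the neighbouring quaternary carbon.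

Step 4
Reactants: 7 vanillin (4-hydroxy-3-methoxybenzaldehyde)
Product: 8 3-methoxy-4-(methoxymethoxy)benzaldehyde
Conditions: MOMCl, iPr2NEt, CH2Cl2, 0 °C → rt
Reagents that add atoms: chloromethyl methyl ether (MOMCl), COCCl
Why: Standard MOM protection of an acidic phenol (O-alkylation of the phenoxide), which leaves the aldehyde untouched.

Step 5
Reactants: 8 3-methoxy-4-(methoxymethoxy)benzaldehyde
Product: 9 [3-methoxy-4-(methoxymethoxy)phenyl]methanol
Conditions: NaBH4, MeOH, 0 °C
Reagents that add atoms: none
Why: Borohydride reduction of an aryl aldehyde to the benzylic alcohol, with the MOM acetal stable under the basic conditions.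

Step 6
Reactants: 9 [3-methoxy-4-(methoxymethoxy)phenyl]methanol
Product: 10 4-(chloromethyl)-2-methoxy-1-(methoxymethoxy)benzene
Conditions: MsCl, Et3N, CH2Cl2, 0 °C → rt; used at once without chromatography
Reagents that add atoms: methanesulfonyl chloride, CS(=O)(=O)Cl
Why: Mesylation of an electron-rich benzylic alcohol followed by in situ displacement of the mesylate by chloride, under basic conditions that spare the MOM ether.

Step 7
Reactants: 6 1-[2,6-dihydroxy-4-(methoxymethoxy)-3-(2-methylbut-3-en-2-yl)phenyl]ethanone; 10 4-(chloromethyl)-2-methoxy-1-(methoxymethoxy)benzene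
Product: 11 1-[2-hydroxy-6-{[3-methoxy-4-(methoxymethoxy)phenyl]methoxy}-4-(methoxymethoxy)-3-(2-methylbut-3-en-2-yl)phenyl]ethanone
Conditions: 10 (1.05 equiv), K2CO3 (1.5 equiv), nBu4NI (cat.), DMF, rt
Reagents that add atoms: none
Why: Williamson ether synthesis in which the 6-OH, with only a hydrogen neighbour, is alkylated, while the 2-OH between the acetyl group and the quaternary carbon of the 1,1-dimethylallyl group is shielded and stays in the chelate, so monoalkylation at the future O1 is expected.

Step 8
Reactants: 11 1-[2-hydroxy-6-{[3-methoxy-4-(methoxymethoxy)phenyl]methoxy}-4-(methoxymethoxy)-3-(2-methylbut-3-en-2-yl)phenyl]ethanone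
Product: 13 1-[6-{[3-methoxy-4-(methoxymethoxy)phenyl]methoxy}-2,4-bis(methoxymethoxy)-3-(2-methylbut-3-en-2-yl)phenyl]ethanone, via sodium phenoxide 12 (not isolated)
Conditions: NaH (1.1 equiv), DMF, 0 °C; then MOMCl, 0 °C → rt
Reagents that add atoms: chloromethyl methyl ether (MOMCl), COCCl
Why: O-alkylation of the preformed sodium phenoxide of the hindered chelated hydroxyl with the small MOM electrophile, an ether being chosen instead of an ester so that the enolate of step 9 has no neighbouring acyl group to attack (no Baker–Venkataraman transfer).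

Step 9
Reactants: 13 1-[6-{[3-methoxy-4-(methoxymethoxy)phenyl]methoxy}-2,4-bis(methoxymethoxy)-3-(2-methylbut-3-en-2-yl)phenyl]ethanone
Product: 15 1-[6-{[3-methoxy-4-(methoxymethoxy)phenyl]methoxy}-2,4-bis(methoxymethoxy)-3-(2-methylbut-3-en-2-yl)phenyl]ethenyl acetate, via potassium enolate 14 (not isolated)
Conditions: KN(SiMe3)2 (1.2 equiv), THF, −78 °C; then Ac2O, −78 → 0 °C
Reagents that add atoms: acetic anhydride, CC(=O)OC(C)=O
Why: Enolate O-acylation, in which the methyl ketone is the only enolisable site and its potassium enolate reacts with acetic anhydride at oxygen to give the enol acetate, under basic conditions that keep the MOM ethers, the benzyl ether and the vinyl group intact.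

Step 10
Reactants: 15 1-[6-{[3-methoxy-4-(methoxymethoxy)phenyl]methoxy}-2,4-bis(methoxymethoxy)-3-(2-methylbut-3-en-2-yl)phenyl]ethenyl acetate
Product: 18 (2S)-2-[3-methoxy-4-(methoxymethoxy)phenyl]-5,7-bis(methoxymethoxy)-6-(2-methylbut-3-en-2-yl)-2,3-dihydro-4H-chromen-4-one, via oxocarbenium ion 16 (not isolated), via O-acetyl oxocarbenium ion 17 (not isolated)
Conditions: DDQ (1.2 equiv), sodium 3,3′-bis(2,4,6-triisopropylphenyl)-1,1′-binaphthyl-2,2′-diyl phosphate (1.1 equiv, whichever enantiomer leads to the 2S flavanone), 2,6-dichloropyridine, 4 Å MS, toluene, −20 °C, high dilution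
Reagents that add atoms: none
Why: Proposed new method: DDQ takes hydride from the O–CH2 group of the ring B benzyl ether, the only C–H whose cation is stabilised by both the ether oxygen and a para-alkoxyaryl ring, and the O-aryl oxocarbenium ion 16 is meant to exchange its hydroquinone monoanion (whose sodium salt should be insoluble in toluene) for the lipophilic chiral phosphate before the enol acetate carbon C3 adds to C2, after which acetyl transfer from cation 17 to the hydroquinone monoanion gives the C4 ketone and frees the phosphate. The closest known reaction types are the DDQ-mediated oxidative C–H cleavage of p-methoxybenzyl ethers with enol acetate trapping to 2-aryltetrahydropyran-4-ones, the DDQ oxidation of 2H-chromenes to O-aryl benzopyrylium ions, and chiral phosphate counter-anion control of additions to oxocarbenium ions; their combination on an acyclic O-aryl benzyl ether is untested. Ring C closes in a 6-endo-trig mode at the C2=O1 unit with the enol C3=C4 bond also inside the new ring (6-(enolendo)-endo-trig). The C2 stereocentre is set by the chiral phosphate alone, which has to shield the Re face of C2 (O1 > C1′ > H) so that C3 adds to the Si face and gives 2S. The step needs site-selective oxidation, secured by the 4′-alkoxy group and by the quaternary allylic carbon of the 1,1-dimethylallyl group, and it needs the product to survive, which the C4 carbonyl helps by destabilising a second cation at C2.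

Step 11
Reactants: 18 (2S)-2-[3-methoxy-4-(methoxymethoxy)phenyl]-5,7-bis(methoxymethoxy)-6-(2-methylbut-3-en-2-yl)-2,3-dihydro-4H-chromen-4-one
Product: 19 (2S)-5,7-dihydroxy-2-(4-hydroxy-3-methoxyphenyl)-6-(2-methylbut-3-en-2-yl)-2,3-dihydro-4H-chromen-4-one (target)
Conditions: HCl (2 M in MeOH), rt → 40 °C
Reagents that add atoms: none
Why: Acid-catalysed methanolysis (transacetalisation) of the three aryl MOM ethers, in a medium that avoids the base-induced ring opening to the chalcone and so keeps C2, and mild enough that the monosubstituted vinyl group of the 1,1-dimethylallyl unit should not add a flanking hydroxyl.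

**Compound list**

1 | 2,4,6-trihydroxyacetophenone | CC(=O)c1c(O)cc(O)cc1O | starting material
2 | prenyl bromide (1-bromo-3-methylbut-2-ene) | CC(C)=CCBr | starting material
3 | 1-[2,6-dihydroxy-4-(3-methylbut-2-enyloxy)phenyl]ethanone | CC(=O)c1c(O)cc(OCC=C(C)C)cc1O | intermediate
4 | 4-acetyl-3,5-dihydroxy-6-(2-methylbut-3-en-2-yl)cyclohexa-2,4-dien-1-one (Claisen dienone, racemic) | CC(=O)C1=C(O)C(C(C)(C)C=C)C(=O)C=C1O | intermediate (not isolated)
5 | 1-[2,4,6-trihydroxy-3-(2-methylbut-3-en-2-yl)phenyl]ethanone | CC(=O)c1c(O)cc(O)c(C(C)(C)C=C)c1O | intermediate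
6 | 1-[2,6-dihydroxy-4-(methoxymethoxy)-3-(2-methylbut-3-en-2-yl)phenyl]ethanone | CC(=O)c1c(O)cc(OCOC)c(C(C)(C)C=C)c1O | intermediate
7 | vanillin (4-hydroxy-3-methoxybenzaldehyde) | COc1cc(C=O)ccc1O | starting material
8 | 3-methoxy-4-(methoxymethoxy)benzaldehyde | COCOc1ccc(C=O)cc1OC | intermediate
9 | [3-methoxy-4-(methoxymethoxy)phenyl]methanol | COCOc1ccc(CO)cc1OC | intermediate
10 | 4-(chloromethyl)-2-methoxy-1-(methoxymethoxy)benzene | COCOc1ccc(CCl)cc1OC | intermediate
11 | 1-[2-hydroxy-6-{[3-methoxy-4-(methoxymethoxy)phenyl]methoxy}-4-(methoxymethoxy)-3-(2-methylbut-3-en-2-yl)phenyl]ethanone | CC(=O)c1c(OCc2ccc(OCOC)c(OC)c2)cc(OCOC)c(C(C)(C)C=C)c1O | intermediate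
12 | sodium phenoxide of 11 | CC(=O)c1c(OCc2ccc(OCOC)c(OC)c2)cc(OCOC)c(C(C)(C)C=C)c1[O-].[Na+] | intermediate (not isolated)
13 | 1-[6-{[3-methoxy-4-(methoxymethoxy)phenyl]methoxy}-2,4-bis(methoxymethoxy)-3-(2-methylbut-3-en-2-yl)phenyl]ethanone | CC(=O)c1c(OCc2ccc(OCOC)c(OC)c2)cc(OCOC)c(C(C)(C)C=C)c1OCOC | intermediate
14 | potassium enolate of 13 | C=C([O-])c1c(OCc2ccc(OCOC)c(OC)c2)cc(OCOC)c(C(C)(C)C=C)c1OCOC.[K+] | intermediate (not isolated)
15 | 1-[6-{[3-methoxy-4-(methoxymethoxy)phenyl]methoxy}-2,4-bis(methoxymethoxy)-3-(2-methylbut-3-en-2-yl)phenyl]ethenyl acetate (key-step precursor) | C=CC(C)(C)c1c(OCOC)cc(OCc2ccc(OCOC)c(OC)c2)c(C(=C)OC(C)=O)c1OCOC | intermediate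
16 | O-aryl oxocarbenium ion from 15 (cation at C2, phosphate counter-ion) | C=CC(C)(C)c1c(OCOC)cc([O+]=Cc2ccc(OCOC)c(OC)c2)c(C(=C)OC(C)=O)c1OCOC | intermediate (not isolated)
17 | (2S)-cyclised O-acetyl oxocarbenium ion (acetylated C4 carbonyl of 18) | C=CC(C)(C)c1c(OCOC)cc2c(c1OCOC)C(=[O+]C(C)=O)C[C@@H](c1ccc(OCOC)c(OC)c1)O2 | intermediate (not isolated)
18 | (2S)-2-[3-methoxy-4-(methoxymethoxy)phenyl]-5,7-bis(methoxymethoxy)-6-(2-methylbut-3-en-2-yl)-2,3-dihydro-4H-chromen-4-one (key-step product) | C=CC(C)(C)c1c(OCOC)cc2c(c1OCOC)C(=O)C[C@@H](c1ccc(OCOC)c(OC)c1)O2 | intermediate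
19 | (2S)-5,7-dihydroxy-2-(4-hydroxy-3-methoxyphenyl)-6-(2-methylbut-3-en-2-yl)-2,3-dihydro-4H-chromen-4-one (CNP0279383.1) | C=CC(C)(C)c1c(O)cc2c(c1O)C(=O)C[C@@H](c1ccc(O)c(OC)c1)O2 | target

**Step count**

Total steps: 11. Longest linear sequence: 8 steps (steps 1, 2, 3, 7, 8, 9, 10, 11, from compound 1).

**Steps most likely to fail**

1. Step 10 (Proposed new method). What may go wrong: ring closure inside the first-formed ion pair with the achiral hydroquinone monoanion before the phosphate takes its place, giving poor facial selectivity; slow hydride loss from an O-aryl ether; further dehydrogenation of the flavanone to the flavone. Fallback by known chemistry, setting out from 13 and coming back at 18: the ring B benzyl ether of 13 is cleaved oxidatively (DDQ, CH2Cl2, pH 7 buffer) to 1-[6-hydroxy-2,4-bis(methoxymethoxy)-3-(2-methylbut-3-en-2-yl)phenyl]ethanone F1, with aldehyde 8 returned. Claisen–Schmidt condensation of F1 with 8 (KOH, EtOH, rt) should give (E)-1-[6-hydroxy-2,4-bis(methoxymethoxy)-3-(2-methylbut-3-en-2-yl)phenyl]-3-[3-methoxy-4-(methoxymethoxy)phenyl]prop-2-en-1-one F2. Oxa-Michael ring closure through the only free hydroxyl (NaOAc, EtOH, reflux) should give the racemic flavanone 2-[3-methoxy-4-(methoxymethoxy)phenyl]-5,7-bis(methoxymethoxy)-6-(2-methylbut-3-en-2-yl)-2,3-dihydro-4H-chromen-4-one F3. Kinetic resolution by asymmetric transfer hydrogenation (Cp*RhCl[(R,R)-TsDPEN] or its antipode, whichever reduces the 2R ketone faster, HCO2H/Et3N, EtOAc, stopped near half conversion) converts the unwanted enantiomer into (2R,4R)-2-[3-methoxy-4-(methoxymethoxy)phenyl]-5,7-bis(methoxymethoxy)-6-(2-methylbut-3-en-2-yl)chroman-4-ol F4 and leaves 18.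

2. Step 2. What may go wrong: the freshly formed ortho-(1,1-dimethylallyl)phenol reacts on at the rearrangement temperature, by addition of a flanking hydroxyl to the vinyl group, by abnormal Claisen isomerisation to a 1,2-dimethylallyl group, or by loss of the prenyl group. Fallback, setting out from 3 and coming back at 5: 3 is heated with N,O-bis(trimethylsilyl)acetamide in PhNEt2, so that it rearranges as 1-[4-(3-methylbut-2-enyloxy)-2,6-bis(trimethylsilyloxy)phenyl]ethanone F5 and the new phenol is silylated as it forms, giving 1-[3-(2-methylbut-3-en-2-yl)-2,4,6-tris(trimethylsilyloxy)phenyl]ethanone F6; mild methanolysis (MeOH, cat. citric acid, rt) then releases 5.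

3. Step 3. What may go wrong: poor site selectivity between the hindered free 4-OH and the unhindered chelated 6-OH, and double protection. Fallback, setting out from 3 and coming back at 6: both chelated hydroxyls of 3 are acetylated (Ac2O, pyridine, DMAP, rt) to 2-acetyl-5-(3-methylbut-2-enyloxy)-1,3-phenylene diacetate F7. Claisen rearrangement (PhNEt2, 185 °C) should give 2-acetyl-5-hydroxy-4-(2-methylbut-3-en-2-yl)-1,3-phenylene diacetate F8, in which the 4-OH is the only free hydroxyl. MOM protection (MOMCl, iPr2NEt, CH2Cl2) gives 2-acetyl-5-(methoxymethoxy)-4-(2-methylbut-3-en-2-yl)-1,3-phenylene diacetate F9, and methanolysis of both acetates (K2CO3, MeOH, rt) gives 6.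

**Further compounds**

F1 | step 10 | 1-[6-hydroxy-2,4-bis(methoxymethoxy)-3-(2-methylbut-3-en-2-yl)phenyl]ethanone | CC(=O)c1c(O)cc(OCOC)c(C(C)(C)C=C)c1OCOC
F2 | step 10 | (E)-1-[6-hydroxy-2,4-bis(methoxymethoxy)-3-(2-methylbut-3-en-2-yl)phenyl]-3-[3-methoxy-4-(methoxymethoxy)phenyl]prop-2-en-1-one | C=CC(C)(C)c1c(OCOC)cc(O)c(C(=O)/C=C/c2ccc(OCOC)c(OC)c2)c1OCOC
F3 | step 10 | racemic 2-[3-methoxy-4-(methoxymethoxy)phenyl]-5,7-bis(methoxymethoxy)-6-(2-methylbut-3-en-2-yl)-2,3-dihydro-4H-chromen-4-one | C=CC(C)(C)c1c(OCOC)cc2c(c1OCOC)C(=O)CC(c1ccc(OCOC)c(OC)c1)O2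
F4 | step 10 | (2R,4R)-2-[3-methoxy-4-(methoxymethoxy)phenyl]-5,7-bis(methoxymethoxy)-6-(2-methylbut-3-en-2-yl)chroman-4-ol | C=CC(C)(C)c1c(OCOC)cc2c(c1OCOC)[C@H](O)C[C@H](c1ccc(OCOC)c(OC)c1)O2
F5 | step 2 | 1-[4-(3-methylbut-2-enyloxy)-2,6-bis(trimethylsilyloxy)phenyl]ethanone | CC(=O)c1c(O[Si](C)(C)C)cc(OCC=C(C)C)cc1O[Si](C)(C)C
F6 | step 2 | 1-[3-(2-methylbut-3-en-2-yl)-2,4,6-tris(trimethylsilyloxy)phenyl]ethanone | CC(=O)c1c(O[Si](C)(C)C)cc(O[Si](C)(C)C)c(C(C)(C)C=C)c1O[Si](C)(C)C
F7 | step 3 | 2-acetyl-5-(3-methylbut-2-enyloxy)-1,3-phenylene diacetate | CC(=O)Oc1cc(OCC=C(C)C)cc(OC(C)=O)c1C(C)=O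
F8 | step 3 | 2-acetyl-5-hydroxy-4-(2-methylbut-3-en-2-yl)-1,3-phenylene diacetate | CC(=O)Oc1cc(O)c(C(C)(C)C=C)c(OC(C)=O)c1C(C)=O
F9 | step 3 | 2-acetyl-5-(methoxymethoxy)-4-(2-methylbut-3-en-2-yl)-1,3-phenylene diacetate | CC(=O)Oc1cc(OCOC)c(C(C)(C)C=C)c(OC(C)=O)c1C(C)=O
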